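**Plan**

- Retrosynthesis: the C4–C5' bond between the two chroman halves is cut first (arylation of a lower-half arene by the upper-half C4 cation). In each half the C2–C3 and O1–C8a bonds of ring C are then cut (one formaldehyde unit bridging a 2-fluoroaryl benzyl ketone), and last the C3–aryl bond (ketone α-arylation).
- Enabling feature: C4 lies between C3 and ring A. A carbonyl at C4 acidifies C3–H and activates a fluorine on C8a ortho to it, so the single CH2–O unit of ring C can be stitched in between C3 and C8a in one operation.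
- Forward: ring C of each half is closed from an acyclic ketone. The upper half is reduced and closed to a pterocarpan, a temporary fifth ring that stores the C4 electrophile; opening it joins the halves. The lower C4 oxygen and the three benzyl groups leave last.
- Stereochemistry: upper C3 comes from asymmetric transfer hydrogenation with dynamic kinetic resolution of the labile isoflavanone. Upper C4 comes from anti attack on the C4 cation (3,4-trans). Lower C3 comes from a second dynamic kinetic resolution after the union.
- Helpers removed on the way: fluoride, both C4 carbonyls, the methoxymethyl group, the pterocarpan ring and the benzyl ethers.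

Key step: step 5

Remark: chroman numbering is used (O1, C2, C3, C4, C4a, C5 to C8, C8a; primed numbers for the aryl ring on C3); the target is read as 3R,4S (aryl groups trans) in the upper half and 3R in the lower half, and the sense of induction known for the (R,R)-configured catalyst with chroman-4-ones is assumed to hold for 3-aryl chroman-4-ones.

**Route**

Step 1
Reactants: 1 1-(2-fluoro-4-hydroxyphenyl)ethan-1-one
Product: 2 1-[4-(benzyloxy)-2-fluorophenyl]ethan-1-one
Conditions: BnBr, K2CO3, acetone, reflux
Reagents that add atoms: benzyl bromide, BrCc1ccccc1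
Why: Williamson ether synthesis on the phenoxide, which is far more nucleophilic than the ketone enolate under carbonate conditions; the benzyl ether keeps the para oxygen neutral so that it does not switch off the later substitution of fluoride.

Step 2
Reactants: 3 3,4-dimethoxyphenol
Product: 4 2-bromo-4,5-dimethoxyphenol
Conditions: NBS, CH2Cl2, −10 → 0 °C
Reagents that add atoms: N-bromosuccinimide, O=C1CCC(=O)N1Br
Why: Electrophilic aromatic bromination should occur at the position ortho to the hydroxyl and para to the 3-methoxy group, the most activated and least hindered site of the ring.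

Step 3
Reactants: 4 2-bromo-4,5-dimethoxyphenol
Product: 5 1-bromo-4,5-dimethoxy-2-(methoxymethoxy)benzene
Conditions: NaH, MOMCl, THF, 0 °C → rt
Reagents that add atoms: chloromethyl methyl ether, COCCl
Why: Williamson-type O-alkylation of the sodium phenoxide installs an acetal protecting group that survives base and palladium catalysis and is removed by acid in step 6.

Step 4
Reactants: 2 1-[4-(benzyloxy)-2-fluorophenyl]ethan-1-one; 5 1-bromo-4,5-dimethoxy-2-(methoxymethoxy)benzene
Product: 6 1-[4-(benzyloxy)-2-fluorophenyl]-2-[4,5-dimethoxy-2-(methoxymethoxy)phenyl]ethan-1-one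
Conditions: Pd2(dba)3, Xantphos, K3PO4, toluene, 90 °C
Reagents that add atoms: none
Why: Palladium-catalysed α-arylation of the methyl ketone (oxidative addition of the aryl bromide to zerovalent palladium, enolate binding, reductive elimination) forms the C3–aryl bond; the ortho substituent of 5 and the weak base K3PO4 should limit diarylation and spare the aryl fluoride.

Step 5
Reactants: 6 1-[4-(benzyloxy)-2-fluorophenyl]-2-[4,5-dimethoxy-2-(methoxymethoxy)phenyl]ethan-1-one
Product: 8 7-(benzyloxy)-3-[4,5-dimethoxy-2-(methoxymethoxy)phenyl]chroman-4-one (racemic), via hydroxymethyl ketone 7 (not isolated)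
Conditions: (CH2O)n, Cs2CO3, DMSO, 25 → 70 °C, argon
Reagents that add atoms: paraformaldehyde (reacts as formaldehyde), C=O
Why: Cs2CO3 deprotonates C3, which is flanked by the C4 carbonyl and an aryl ring; the enolate adds to formaldehyde to form the C2–C3 bond, and the primary alkoxide of 7 then attacks the fluorine-bearing C8a ortho to the carbonyl and expels fluoride through a Meisenheimer-type enolate, forming the O1–C8a bond. The closest known reaction type is the tandem C–C bond formation/intramolecular SNAr annulation of ortho-fluoroaryl ketones (here a crossed aldol addition followed by aryl ether formation), as used for chromones and chroman-4-ones. Ring C closes by a six-membered addition–elimination that is 6-endo-trig with respect to the C4a=C8a bond, which relays the charge to the C4 oxygen. C3 is created without control and stays configurationally labile next to the ketone, which is intended because it is fixed in step 6 by dynamic kinetic resolution. The step needs ring closure to outrun dehydration of 7 to the α-methylene ketone and a second hydroxymethylation; the aldol addition and the hydration of that enone are reversible whereas fluoride loss is not, the alkoxide is held within reach of C8a, and only the fluorine ortho to the carbonyl is activated, so the equilibria should drain into 8.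

Step 6
Reactants: 8 7-(benzyloxy)-3-[4,5-dimethoxy-2-(methoxymethoxy)phenyl]chroman-4-one
Product: 11 (6aR,11aR)-3-(benzyloxy)-8,9-dimethoxypterocarpan, via cis-isoflavan-4-ol MOM ether 9 (not isolated), via cis-2'-hydroxyisoflavan-4-ol 10 (not isolated)
Conditions: RuCl[(R,R)-TsDPEN](p-cymene), HCO2H–Et3N (5:2), EtOAc, 40 °C; then solvent switch to THF, 3 M HCl (aq), 45 °C
Reagents that add atoms: none
Why: Noyori-type asymmetric transfer hydrogenation with dynamic kinetic resolution, in which C3 epimerises through the enol under Et3N while the catalyst should reduce the (3R)-ketone from the face anti to the C3 aryl group to give the cis (3R,4R) alcohol; acid then removes the acetal and the 2'-hydroxyl captures the C4 benzylic cation, which can only give the cis ring fusion.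

Step 7
Reactants: 12 2-bromo-5-methoxyphenol
Product: 13 2-(benzyloxy)-1-bromo-4-methoxybenzene
Conditions: BnBr, K2CO3, acetone, reflux
Reagents that add atoms: benzyl bromide, BrCc1ccccc1
Why: Williamson ether synthesis on the phenoxide gives the benzyl ether that protects the lower-half 2'-oxygen until the last step.

Step 8
Reactants: 2 1-[4-(benzyloxy)-2-fluorophenyl]ethan-1-one; 13 2-(benzyloxy)-1-bromo-4-methoxybenzene
Product: 14 1-[4-(benzyloxy)-2-fluorophenyl]-2-[2-(benzyloxy)-4-methoxyphenyl]ethan-1-one
Conditions: Pd2(dba)3, Xantphos, K3PO4, toluene, 90 °C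
Reagents that add atoms: none
Why: The same palladium-catalysed ketone α-arylation as in step 4 forms the C3–aryl bond of the lower half.

Step 9
Reactants: 14 1-[4-(benzyloxy)-2-fluorophenyl]-2-[2-(benzyloxy)-4-methoxyphenyl]ethan-1-one
Product: 16 7-(benzyloxy)-3-[2-(benzyloxy)-4-methoxyphenyl]chroman-4-one (racemic), via hydroxymethyl ketone 15 (not isolated)
Conditions: (CH2O)n, Cs2CO3, DMSO, 25 → 70 °C, argon
Reagents that add atoms: paraformaldehyde (reacts as formaldehyde), C=O
Why: The same crossed aldol/intramolecular SNAr annulation as in step 5 closes ring C of the lower half, and the labile C3 stereocentre is again left for a later dynamic kinetic resolution.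

Step 10
Reactants: 11 (6aR,11aR)-3-(benzyloxy)-8,9-dimethoxypterocarpan; 16 7-(benzyloxy)-3-[2-(benzyloxy)-4-methoxyphenyl]chroman-4-one (1.3 equiv)
Product: 17 7-(benzyloxy)-3-{2-(benzyloxy)-5-[(3R,4S)-7-(benzyloxy)-3-(2-hydroxy-4,5-dimethoxyphenyl)chroman-4-yl]-4-methoxyphenyl}chroman-4-one (both epimers at the labile C3 of the chromanone)
Conditions: TsOH·H2O (10 mol%), HFIP–CH2Cl2 (1:1), 0 °C → rt
Reagents that add atoms: none
Why: Acid-catalysed opening of the benzylic aryl ether of 11 gives the C4 cation stabilised by the para benzyloxy group, which C5' of 16 (para to benzyloxy, ortho to methoxy, while ring A of 16 is deactivated by its C4 carbonyl) should take up in a Friedel–Crafts alkylation on the face anti to the C3 aryl group, setting the 3,4-trans (4S) configuration; pterocarpans are established electrophiles of this kind.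

Step 11
Reactants: 17 7-(benzyloxy)-3-{2-(benzyloxy)-5-[(3R,4S)-7-(benzyloxy)-3-(2-hydroxy-4,5-dimethoxyphenyl)chroman-4-yl]-4-methoxyphenyl}chroman-4-one
Product: 18 (3R,4R)-7-(benzyloxy)-3-{2-(benzyloxy)-5-[(3R,4S)-7-(benzyloxy)-3-(2-hydroxy-4,5-dimethoxyphenyl)chroman-4-yl]-4-methoxyphenyl}chroman-4-ol
Conditions: RuCl[(R,R)-TsDPEN](p-cymene), HCO2H–Et3N (5:2), DMF, 40 °C
Reagents that add atoms: none
Why: In this second asymmetric transfer hydrogenation with dynamic kinetic resolution the two C3 epimers of the chromanone interconvert under Et3N, and the catalyst, not the remote upper half, should select the (3R)-ketone and deliver hydride anti to the aryl group to give the cis (3R,4R) alcohol.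

Step 12
Reactants: 18 (3R,4R)-7-(benzyloxy)-3-{2-(benzyloxy)-5-[(3R,4S)-7-(benzyloxy)-3-(2-hydroxy-4,5-dimethoxyphenyl)chroman-4-yl]-4-methoxyphenyl}chroman-4-ol
Product: 19 (3R,4S)-4-{4-hydroxy-5-[(3R)-7-hydroxychroman-3-yl]-2-methoxyphenyl}-3-(2-hydroxy-4,5-dimethoxyphenyl)chroman-7-ol (CNP0217096.1)
Conditions: H2 (3 bar), 10% Pd/C, EtOAc–EtOH, AcOH, 25 °C
Reagents that add atoms: none
Why: Palladium-catalysed hydrogenolysis should cleave the three benzyl ethers and the electron-rich benzylic C4–OH bond of the lower half (as in the reduction of isoflavan-4-ols to isoflavans), and no bond at a stereocentre that is kept is broken.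

**Compound list**

1 | 1-(2-fluoro-4-hydroxyphenyl)ethan-1-one | CC(=O)c1ccc(O)cc1F | starting material
2 | 1-[4-(benzyloxy)-2-fluorophenyl]ethan-1-one | CC(=O)c1ccc(OCc2ccccc2)cc1F | intermediate
3 | 3,4-dimethoxyphenol | COc1ccc(O)cc1OC | starting material
4 | 2-bromo-4,5-dimethoxyphenol | COc1cc(O)c(Br)cc1OC | intermediate
5 | 1-bromo-4,5-dimethoxy-2-(methoxymethoxy)benzene | COCOc1cc(OC)c(OC)cc1Br | intermediate
6 | 1-[4-(benzyloxy)-2-fluorophenyl]-2-[4,5-dimethoxy-2-(methoxymethoxy)phenyl]ethan-1-one | COCOc1cc(OC)c(OC)cc1CC(=O)c1ccc(OCc2ccccc2)cc1F | intermediate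
7 | 1-[4-(benzyloxy)-2-fluorophenyl]-2-[4,5-dimethoxy-2-(methoxymethoxy)phenyl]-3-hydroxypropan-1-one (racemic) | COCOc1cc(OC)c(OC)cc1C(CO)C(=O)c1ccc(OCc2ccccc2)cc1F | intermediate (not isolated)
8 | 7-(benzyloxy)-3-[4,5-dimethoxy-2-(methoxymethoxy)phenyl]chroman-4-one (racemic) | COCOc1cc(OC)c(OC)cc1C1COc2cc(OCc3ccccc3)ccc2C1=O | intermediate
9 | (3R,4R)-7-(benzyloxy)-3-[4,5-dimethoxy-2-(methoxymethoxy)phenyl]chroman-4-ol | COCOc1cc(OC)c(OC)cc1[C@@H]1COc2cc(OCc3ccccc3)ccc2[C@@H]1O | intermediate (not isolated)
10 | (3R,4R)-7-(benzyloxy)-3-(2-hydroxy-4,5-dimethoxyphenyl)chroman-4-ol | COc1cc(O)c(cc1OC)[C@@H]1COc2cc(OCc3ccccc3)ccc2[C@@H]1O | intermediate (not isolated)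
11 | (6aR,11aR)-3-(benzyloxy)-8,9-dimethoxy-6a,11a-dihydro-6H-[1]benzofuro[3,2-c]chromene (pterocarpan) | COc1cc2c(cc1OC)[C@@H]1COc3cc(OCc4ccccc4)ccc3[C@@H]1O2 | intermediate
12 | 2-bromo-5-methoxyphenol | COc1ccc(Br)c(O)c1 | starting material
13 | 2-(benzyloxy)-1-bromo-4-methoxybenzene | COc1ccc(Br)c(OCc2ccccc2)c1 | intermediate
14 | 1-[4-(benzyloxy)-2-fluorophenyl]-2-[2-(benzyloxy)-4-methoxyphenyl]ethan-1-one | COc1ccc(CC(=O)c2ccc(OCc3ccccc3)cc2F)c(OCc2ccccc2)c1 | intermediate
15 | 1-[4-(benzyloxy)-2-fluorophenyl]-2-[2-(benzyloxy)-4-methoxyphenyl]-3-hydroxypropan-1-one (racemic) | COc1ccc(C(CO)C(=O)c2ccc(OCc3ccccc3)cc2F)c(OCc2ccccc2)c1 | intermediate (not isolated)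
16 | 7-(benzyloxy)-3-[2-(benzyloxy)-4-methoxyphenyl]chroman-4-one (racemic) | COc1ccc(C2COc3cc(OCc4ccccc4)ccc3C2=O)c(OCc2ccccc2)c1 | intermediate
17 | 7-(benzyloxy)-3-{2-(benzyloxy)-5-[(3R,4S)-7-(benzyloxy)-3-(2-hydroxy-4,5-dimethoxyphenyl)chroman-4-yl]-4-methoxyphenyl}chroman-4-one (epimers at C3 of the chromanone) | COc1cc(O)c(cc1OC)[C@@H]2COc3cc(OCc4ccccc4)ccc3[C@H]2c5cc(C6COc7cc(OCc8ccccc8)ccc7C6=O)c(OCc9ccccc9)cc5OC | intermediate
18 | (3R,4R)-7-(benzyloxy)-3-{2-(benzyloxy)-5-[(3R,4S)-7-(benzyloxy)-3-(2-hydroxy-4,5-dimethoxyphenyl)chroman-4-yl]-4-methoxyphenyl}chroman-4-ol | COc1cc(O)c(cc1OC)[C@@H]2COc3cc(OCc4ccccc4)ccc3[C@H]2c5cc([C@@H]6COc7cc(OCc8ccccc8)ccc7[C@@H]6O)c(OCc9ccccc9)cc5OC | intermediate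
19 | (3R,4S)-4-{4-hydroxy-5-[(3R)-7-hydroxychroman-3-yl]-2-methoxyphenyl}-3-(2-hydroxy-4,5-dimethoxyphenyl)chroman-7-ol | COc1cc(O)c([C@@H]2COc3cc(O)ccc3[C@H]2c2cc([C@@H]3COc4cc(O)ccc4C3)c(O)cc2OC)cc1OC | target

**Step count and risks**

Total step count: 12. Longest linear sequence: 8 steps (3 → 4 → 5 → 6 → 8 → 11 → 17 → 18 → 19).

Steps most likely to fail:

1. Step 10. The C4 cation may lose the C3 proton faster than it is arylated, which would erase the upper C3 stereocentre through the achiral chromene. Alkylation may also stray to another ring position or continue on the product. The fallback sets out from 11 and separates ionisation from arylation. Opening of 11 with benzyl mercaptan and SnCl4 in CH2Cl2 at low temperature should give (3R,4S)-7-(benzyloxy)-4-(benzylsulfanyl)-3-(2-hydroxy-4,5-dimethoxyphenyl)chroman F1. The sulfide is then activated by the thiophile AgBF4 in CH2Cl2 at 0 °C in the presence of 16, under aprotic conditions that disfavour proton loss. The fallback returns to the route at 17.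

2. Step 5. Dehydration of the hydroxymethyl ketone and Michael addition of unreacted enolate to the resulting enone may outpace an aryl ether closure that is slowed by the donating para benzyloxy group. The fallback sets out from 6 and raises the oxidation level so that no β-hydroxy ketone is involved. Claisen formylation with ethyl formate and NaH in THF should give 3-[4-(benzyloxy)-2-fluorophenyl]-2-[4,5-dimethoxy-2-(methoxymethoxy)phenyl]-3-oxopropanal F2 as its sodium enolate. Heating this in DMF should close ring C through SNAr by the enolate oxygen, giving 7-(benzyloxy)-3-[4,5-dimethoxy-2-(methoxymethoxy)phenyl]-4H-chromen-4-one F3. Transfer hydrogenation of this isoflavone with the catalyst of step 6 (conjugate reduction, then ketone reduction with dynamic kinetic resolution) returns to the route at 9, which is carried through the acid stage of step 6.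

3. Step 12. Acid-promoted dehydration of the lower-half benzylic alcohol to the chromene, followed by unselective hydrogenation, would scramble the lower C3 stereocentre. The fallback sets out from 18 and removes the hydroxyl by hydride transfer before any hydrogenation. Et3SiH and BF3·OEt2 in CH2Cl2 at −78 °C should give (3R,4S)-7-(benzyloxy)-4-{4-(benzyloxy)-5-[(3R)-7-(benzyloxy)chroman-3-yl]-2-methoxyphenyl}-3-(2-hydroxy-4,5-dimethoxyphenyl)chroman F4. Neutral hydrogenolysis (H2, 10% Pd/C, EtOAc–EtOH) then removes the benzyl groups and returns to the route at 19.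

**Further compounds**

F1 | step 10 | (3R,4S)-7-(benzyloxy)-4-(benzylsulfanyl)-3-(2-hydroxy-4,5-dimethoxyphenyl)chroman | COc1cc(O)c(cc1OC)[C@@H]2COc3cc(OCc4ccccc4)ccc3[C@H]2SCc5ccccc5
F2 | step 5 | 3-[4-(benzyloxy)-2-fluorophenyl]-2-[4,5-dimethoxy-2-(methoxymethoxy)phenyl]-3-oxopropanal | COCOc1cc(OC)c(OC)cc1C(C=O)C(=O)c1ccc(OCc2ccccc2)cc1F
F3 | step 5 | 7-(benzyloxy)-3-[4,5-dimethoxy-2-(methoxymethoxy)phenyl]-4H-chromen-4-one | COCOc1cc(OC)c(OC)cc1C2=COc3cc(OCc4ccccc4)ccc3C2=O
F4 | step 12 | (3R,4S)-7-(benzyloxy)-4-{4-(benzyloxy)-5-[(3R)-7-(benzyloxy)chroman-3-yl]-2-methoxyphenyl}-3-(2-hydroxy-4,5-dimethoxyphenyl)chroman | COc1cc(O)c(cc1OC)[C@@H]2COc3cc(OCc4ccccc4)ccc3[C@H]2c5cc([C@@H]6COc7cc(OCc8ccccc8)ccc7C6)c(OCc9ccccc9)cc5OC
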